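Compound numbers used below (full list after the steps): 1 pentane-2,4-dione; 2 methyl octanoate; 3 dianion of 1; 4 tridecane-2,4,6-trione; 5 carbon dioxide; 6 trianion of 4; 7 3,5,7-trioxotetradecanoic acid; 8 cyclic aldol adduct; 9 2-heptyl-4,6-dihydroxybenzoic acid; 10 benzyl ester of 9; 11 orsellinic acid; 12 tribenzyl orsellinate; 13 2,4-bis(benzyloxy)-6-methylbenzoic acid; 14 its acid chloride; 15 protected depside; 16 target.

## Analysis of the target

Target 16 is a depside: two benzene rings joined by a single aryl ester. Ring A is 2-heptyl-4,6-dihydroxybenzoic acid acylated on O-4, and ring B is the 2,4-dihydroxy-6-methylbenzoyl (orsellinoyl) unit. There is no stereocentre, so the problem is one of regio- and chemoselectivity only. The sensitive groups are the depside ester (a phenyl ester and therefore an acyl donor towards hydroxide, alkoxide and amines), the free resorcylic acid of ring A (which loses CO2 on heating or in strong acid) and three free phenols. The first difficulty is that ring A carries four substituents in fixed positions, with the carboxyl wedged between the heptyl group and a hydroxyl. The second is that the 4-hydroxyl of ring A must be told apart from its 6-hydroxyl and from the phenols of ring B, with a final deprotection that spares the depside ester. The strategy rests on the fact that the six ring carbons of ring A, the carboxyl carbon and the heptyl chain form one unbranched fourteen-carbon chain oxygenated on every second carbon: ring carbons C6 and C4 are chain C3 and C5 of 3,5,7-trioxotetradecanoic acid 7, and the ring bond C1–C2 is the bond between chain C2 and chain C7.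

## Retrosynthetic reasoning

**16 from 15.** The last operation removes three benzyl groups from 15, one from the carboxyl of ring A and two from the phenols of ring B. Benzyl is chosen for all three because hydrogenolysis is neutral and leaves an aryl ester and a free resorcylic acid alone. Any hydrolytic or Lewis-acidic unmasking would put the depside bond at risk.

**15 from 10 and 14.** The depside C(=O)–O bond is cut. This divides the molecule into two rings of similar size and makes the route convergent. The forward reaction has to acylate the 4-hydroxyl of 10 and not the 6-hydroxyl. The 6-hydroxyl is hydrogen-bonded to the neighbouring ester carbonyl and sterically flanked, while the 4-hydroxyl is more acidic and open, so the substrate itself should direct the acyl group.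

**14 from 11 through 12 and 13.** Ring B is bought complete as orsellinic acid 11, so no ring bond is made here. All three acidic positions are benzylated to 12, the ester is hydrolysed to 13 and the acid is activated as 14. This costs three steps but only protection and activation chemistry.

**10 from 9.** The carboxyl of ring A is masked as its benzyl ester so that it cannot form a mixed anhydride with 14 and so that it falls off in the same hydrogenolysis as the ethers. The forward step must alkylate the carboxylate without touching the phenols.

**9 from 7 through 8.** The ring bond between the carboxyl-bearing carbon and the heptyl-bearing carbon is cut, and the two phenols are read as ketones. This unfolds ring A into the open-chain triketo acid 7, in which every ring carbon, the carboxyl and the side chain are already in place with the correct oxygen pattern. No arene has to be substituted regioselectively. The forward reaction is an intramolecular aldol addition of chain C2 to the C7 ketone giving 8, which aromatizes by dehydration and enolization. It has to choose this fold over the other cyclization modes open to 7.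

**7 from 4 and 5.** The C1–C2 bond of the chain is cut, which takes the carboxyl off as carbon dioxide 5 and leaves the triketone 4. Forward, the terminal methyl of 4 is the last and most basic site of the trianion 6 and should be the one that is carboxylated.

**4 from 1 and 2.** The bond between C5 and C6 of the triketone is cut. Pentane-2,4-dione 1 supplies five carbons as its dianion 3 and methyl octanoate 2 supplies the acyl carbon and the heptyl chain. Both are bulk chemicals, and the step is a Claisen-type acylation at the terminal carbanion of 3.

## Alternatives that were turned down

**Alternative 1:** The depside ester would be cut at two bonds at once, the aryl–carbonyl bond and the carbonyl–oxygen bond. Ring B then arrives as 1,5-bis(benzyloxy)-2-iodo-3-methylbenzene A1, the carbonyl as carbon monoxide A2 and ring A as the phenol 10. In the forward step the catalyst would be formed from palladium diacetate A3 and the wide-bite-angle diphosphine Xantphos A4. A1 would undergo oxidative addition at zerovalent palladium and A2 would insert. The aroyl–palladium species would then be captured by the 4-hydroxyl of 10 to give benzyl 4-{[2,4-bis(benzyloxy)-6-methylbenzoyl]oxy}-2-heptyl-6-hydroxybenzoate A5, and A5 is the same structure as 15.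
- For it: ring B needs no carboxyl group, so A1 is two steps (benzylation, iodination) from a cheap diphenol. The hydrolysis of a hindered ester and the handling of a moisture-sensitive acid chloride (steps 6 and 7) would disappear. On the ring B branch this alternative is the shorter one.
- Against it: A1 is substituted on both ortho positions, so the catalyst from A3 and A4 has to turn over on a hindered aryl iodide. The nucleophile is an electron-poor phenol that must compete as its phenoxide, and the base needed for that can also ionize the 6-hydroxyl. A5 is an activated aryl ester that phenoxide can cleave again under the same hot, basic conditions.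
- Comparison: the step does nothing for ring A, which would still have to be made as 10. The chosen route pays more steps on ring B, but it couples with a stoichiometric acyl chloride whose outcome does not depend on catalytic turnover of A3 and A4, and it places its strategic step on the real structural problem.

**Alternative 2:** Ring A would be cut into a four-carbon vinylketene and a two-carbon alkyne. Irradiation of benzyl 2-diazo-4-methylidene-3-oxoundecanoate A6 should cause a Wolff rearrangement to the ester-substituted vinylketene benzyl 3-methylidene-2-(oxomethylidene)decanoate A7. A7 would combine with ethoxyethyne A8 by (2+2) cycloaddition, four-electron opening of the cyclobutenone and six-electron closure of the dienylketene. Tautomerization would give benzyl 6-ethoxy-2-heptyl-4-hydroxybenzoate A9.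
- For it: the regiochemistry is fixed by the pericyclic sequence and no other fold is possible. A9 has the 4-hydroxyl free and O-6 capped, a cleaner differentiation than the hydrogen-bond argument used in step 8. On both points it is stronger than the chosen route.
- Against it: A6 needs a 2-methylidene acyl unit, chain extension to the β-keto ester and a diazo transfer, clearly more than the two steps to 7. The ketene carbon of A7 is fully substituted and carries an ester, which slows the (2+2) step and opens a competing hetero-(4+2) addition of A8 across the O=C–C=C=O unit. The ethyl ether of A9 must be cleaved later by a Lewis acid, either next to the benzyl ester before coupling or next to the depside ester after it.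
- Comparison: the chosen route offers a shorter sequence from bulk aliphatic materials, no diazo compound or photochemistry, and a ring A that needs no ether cleavage.

**Alternative 3:** Ring A would be cut at the C1–C6 and C2–C3 bonds into benzyl dec-2-ynoate A10 and 1,1-dimethoxy-3-(trimethylsilyloxy)buta-1,3-diene A11. A (4+2) cycloaddition, followed by loss of one methoxy group and of the silyl group, would give benzyl 2-heptyl-4-hydroxy-6-methoxybenzoate A12.
- For it: the polarities match, since the nucleophilic CH2 terminus of A11 meets the β-carbon of A10. Regiocontrol is therefore better defined than in an aldol fold with competing closures. Both components are one or two steps from a terminal alkyne and an acetoacetate ester, and the route is convergent and about as short as the chosen one up to the stage of 10.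
- Against it: A10 is a poor dienophile, activated by one ester only and carrying an alkyl group on the reacting β-carbon. It would need temperatures at which the ketene-acetal diene A11 is not stable. Lewis-acid activation changes the mechanism to a stepwise conjugate addition that can stop at open-chain adducts. The methyl ether of A12 must be removed by a Lewis acid to reach 10, in the presence of the benzyl ester.
- Comparison: the chosen route delivers the resorcylic acid with both phenols free and at the correct oxidation level in the ring-forming step itself.

Key step: step 3

Assumption: LiN(iPr)2 is used as the commercial solution, and 7 is carried into step 3 crude and cold without purification, because β-keto acids lose CO2 on standing.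

## Route

**Step 1**
Reactants: 1 pentane-2,4-dione; 2 methyl octanoate
Product: 4 tridecane-2,4,6-trione, via dilithium penta-1,3-diene-2,4-diolate 3 (not isolated)
Conditions: LiN(iPr)2 (2.0 equiv per 1), THF, −78 → 0 °C; then 2 (0.5 equiv per 1), 0 °C → rt; aq. HCl
Reagents that add atoms: none
Why: Claisen-type acylation of a 1,3-diketone dianion: the terminal carbanion of 3 is far more basic and nucleophilic than the internal delocalized enolate carbon and attacks the ester carbonyl of 2. The second equivalent of 3 takes the proton of the more acidic triketone as it forms, so 2 should be consumed completely.

**Step 2**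
Reactants: 4 tridecane-2,4,6-trione; 5 carbon dioxide
Product: 7 3,5,7-trioxotetradecanoic acid, via trilithium trideca-1,3,5-triene-2,4,6-triolate 6 (not isolated)
Conditions: LiN(iPr)2 (3.3 equiv), THF, 0 °C; then transfer onto excess solid CO2 in Et2O, −78 °C; cold aq. HCl to pH 2, Et2O extraction at 0 °C
Reagents that add atoms: none
Why: Carboxylation of a triketone trianion: once the two internal methylenes are ionized, the third deprotonation should go kinetically to the unhindered terminal methyl and not to the C7 methylene, and this most basic carbon adds to CO2. Inverse addition keeps the trianion from being quenched by the more acidic product.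

**Step 3**
Reactants: 7 3,5,7-trioxotetradecanoic acid
Product: 9 2-heptyl-4,6-dihydroxybenzoic acid, via 2-heptyl-2-hydroxy-4,6-dioxocyclohexane-1-carboxylic acid 8 (not isolated)
Conditions: aq. KH2PO4/K2HPO4 buffer (0.2 M, pH 6.5)–THF 4:1, degassed, 20 °C; then aq. HCl to pH 2 at 0 °C, EtOAc
Reagents that add atoms: none
Why: At pH 6.5 the carboxyl of 7 is ionized and the polyketone chain is largely enolized; the enol(ate) of the C3 ketone, nucleophilic at C2, adds to the C7 ketone to give the cyclic aldol 8, which loses water and tautomerizes at its two remaining ketones to the aromatic acid 9. The closest known reaction type is the aldol cyclization of 3,5,7-triketo acids to 6-substituted β-resorcylic acids in weakly acidic to neutral water, the laboratory counterpart of orsellinic acid biosynthesis. The single ring closes in a 6-(enolendo)-exo-trig mode, C2 attacking the exocyclic C7=O, which is geometrically favourable. No stereocentre survives: the two centres of 8 form without control as a diastereomer mixture and are erased by dehydration and aromatization. The step must prefer this fold over Claisen closure of C6 onto C1, lactonization of the C5 enol oxygen onto C1, the alternative aldol of C8 onto C3, and simple decarboxylation. The first two need C1 as an acyl donor and are shut off because C1 is a carboxylate; decarboxylation needs the protonated acid and is slowed for the same reason. The C8 aldol is disfavoured because C8 is activated by one carbonyl only, while C2 lies between the carboxyl and the C3 carbonyl. Aromatization is irreversible and pulls the reversible aldol equilibrium towards 9.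

**Step 4**
Reactants: 9 2-heptyl-4,6-dihydroxybenzoic acid
Product: 10 benzyl 2-heptyl-4,6-dihydroxybenzoate
Conditions: BnBr (1.05 equiv), KHCO3 (1.1 equiv), DMF, rt
Reagents that add atoms: benzyl bromide, BrCc1ccccc1
Why: O-Alkylation of a carboxylate (SN2 on benzyl bromide): KHCO3 ionizes only the carboxylic acid and leaves both phenols protonated, so the benzyl group should go to the carboxyl oxygen alone. Room temperature avoids decarboxylation of the resorcylic acid.

**Step 5**
Reactants: 11 orsellinic acid (2,4-dihydroxy-6-methylbenzoic acid)
Product: 12 benzyl 2,4-bis(benzyloxy)-6-methylbenzoate
Conditions: BnBr (3.5 equiv), K2CO3 (4 equiv), DMF, rt then 60 °C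
Reagents that add atoms: benzyl bromide, BrCc1ccccc1
Why: Williamson etherification together with carboxylate alkylation: the carboxylate reacts first at room temperature, which blocks decarboxylation. Warming then drives benzylation of the 4-hydroxyl and of the hydrogen-bonded 2-hydroxyl.

**Step 6**
Reactants: 12 benzyl 2,4-bis(benzyloxy)-6-methylbenzoate
Product: 13 2,4-bis(benzyloxy)-6-methylbenzoic acid
Conditions: KOH (5 equiv), DMSO–H2O 4:1, 90 °C; then aq. HCl
Reagents that add atoms: potassium hydroxide, [K+].[OH-]
Why: Saponification of a hindered benzoate: hydroxide in aqueous DMSO is nucleophilic enough to cleave the di-ortho-substituted benzyl ester, while aryl benzyl ethers are inert to base.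

**Step 7**
Reactants: 13 2,4-bis(benzyloxy)-6-methylbenzoic acid
Product: 14 2,4-bis(benzyloxy)-6-methylbenzoyl chloride
Conditions: (COCl)2 (1.5 equiv), DMF (cat.), CH2Cl2, 0 °C → rt; evaporation, crude 14 used at once
Reagents that add atoms: oxalyl chloride, O=C(Cl)C(=O)Cl
Why: Acid chloride formation through the chloroiminium salt generated from DMF and oxalyl chloride. The conditions are cold and only mildly acidic, so the benzyl ethers should stay in place, and the gaseous by-products leave on evaporation.

**Step 8**
Reactants: 10 benzyl 2-heptyl-4,6-dihydroxybenzoate; 14 2,4-bis(benzyloxy)-6-methylbenzoyl chloride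
Product: 15 benzyl 4-{[2,4-bis(benzyloxy)-6-methylbenzoyl]oxy}-2-heptyl-6-hydroxybenzoate
Conditions: Et3N (1.5 equiv), DMAP (0.1 equiv), CH2Cl2, 0 °C → rt
Reagents that add atoms: none
Why: Acyl transfer to a phenol with nucleophilic catalysis by DMAP through the N-acylpyridinium ion. The 4-hydroxyl of 10 is the more acidic and unhindered one, whereas the 6-hydroxyl is held in a hydrogen bond to the ester carbonyl and flanked by the ester, so monoacylation at O-4 is expected with one equivalent of 14.

**Step 9**
Reactants: 15 benzyl 4-{[2,4-bis(benzyloxy)-6-methylbenzoyl]oxy}-2-heptyl-6-hydroxybenzoate
Product: 16 4-[(2,4-dihydroxy-6-methylbenzoyl)oxy]-2-heptyl-6-hydroxybenzoic acid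
Conditions: H2 (1 atm), 10% Pd/C, EtOAc, rt
Reagents that add atoms: none
Why: Hydrogenolysis of benzylic C–O bonds: the benzyl ester and both benzyl ethers are cleaved, whereas the depside linkage is an aryl ester without a benzylic C–O bond and should not be touched. Neutral conditions at room temperature keep the resorcylic acid from decarboxylating.

## Compound list

1 | pentane-2,4-dione | CC(=O)CC(C)=O | starting material
2 | methyl octanoate | CCCCCCCC(=O)OC | starting material
3 | dilithium penta-1,3-diene-2,4-diolate (dianion of 1) | [Li+].[Li+].C=C([O-])C=C(C)[O-] | intermediate (not isolated)
4 | tridecane-2,4,6-trione | CCCCCCCC(=O)CC(=O)CC(C)=O | intermediate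
5 | carbon dioxide | O=C=O | starting material
6 | trilithium trideca-1,3,5-triene-2,4,6-triolate (trianion of 4) | [Li+].[Li+].[Li+].C=C([O-])C=C([O-])C=C([O-])CCCCCCC | intermediate (not isolated)
7 | 3,5,7-trioxotetradecanoic acid | CCCCCCCC(=O)CC(=O)CC(=O)CC(=O)O | intermediate
8 | 2-heptyl-2-hydroxy-4,6-dioxocyclohexane-1-carboxylic acid (mixture of diastereomers, both centres lost on aromatization) | CCCCCCCC1(O)CC(=O)CC(=O)C1C(=O)O | intermediate (not isolated)
9 | 2-heptyl-4,6-dihydroxybenzoic acid | CCCCCCCc1cc(O)cc(O)c1C(=O)O | intermediate
10 | benzyl 2-heptyl-4,6-dihydroxybenzoate | CCCCCCCc1cc(O)cc(O)c1C(=O)OCc1ccccc1 | intermediate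
11 | orsellinic acid (2,4-dihydroxy-6-methylbenzoic acid) | Cc1cc(O)cc(O)c1C(=O)O | starting material
12 | benzyl 2,4-bis(benzyloxy)-6-methylbenzoate | Cc1cc(OCc2ccccc2)cc(OCc2ccccc2)c1C(=O)OCc1ccccc1 | intermediate
13 | 2,4-bis(benzyloxy)-6-methylbenzoic acid | Cc1cc(OCc2ccccc2)cc(OCc2ccccc2)c1C(=O)O | intermediate
14 | 2,4-bis(benzyloxy)-6-methylbenzoyl chloride | Cc1cc(OCc2ccccc2)cc(OCc2ccccc2)c1C(=O)Cl | intermediate
15 | benzyl 4-{[2,4-bis(benzyloxy)-6-methylbenzoyl]oxy}-2-heptyl-6-hydroxybenzoate | CCCCCCCc1cc(OC(=O)c2c(C)cc(OCc3ccccc3)cc2OCc2ccccc2)cc(O)c1C(=O)OCc1ccccc1 | intermediate
16 | 4-[(2,4-dihydroxy-6-methylbenzoyl)oxy]-2-heptyl-6-hydroxybenzoic acid | CCCCCCCc1cc(OC(=O)c2c(C)cc(O)cc2O)cc(O)c1C(=O)O | target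

## Step count and risk

Total: 9 steps. Longest linear sequence: 6 steps (1, 2, 3, 4, 8, 9). The ring B branch (steps 5 to 7) joins at step 8.

**Step 3 (key step).** The ring closure competes with loss of CO2 from the β-keto acid before cyclization, with lactonization through the C5 enol oxygen, and with closure along the other aldol mode (C8 onto C3). It may also be slow if the amphiphilic substrate aggregates in water. The balance of these pathways depends on pH and cannot be predicted exactly for a heptyl chain. Fallback: set out from 13, which the route makes anyway. Double deprotonation with LiN(iPr)2 in THF at −78 °C (carboxylate plus lateral lithiation of the ortho methyl group) and alkylation with 1-iodohexane should give 2,4-bis(benzyloxy)-6-heptylbenzoic acid F1. Hydrogenolysis over Pd/C then gives 9, where the route is rejoined. This gives up ring construction and instead lengthens the methyl group of an orsellinate skeleton.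

**Step 2.** The third deprotonation may go partly to the C7 methylene instead of the methyl, the product may transfer a proton to unreacted trianion, and CO2 may be lost during the acidic work-up. Fallback: set out from 2. Benzyl 3,5-dioxohexanoate F2 is prepared from the dianion of benzyl 3-oxobutanoate (NaH, then n-BuLi) and N-methoxy-N-methylacetamide. F2 is converted with LiN(iPr)2 into its trianion and acylated at the terminal methyl by 2, giving benzyl 3,5,7-trioxotetradecanoate F3. Here the carboxyl carbon is present from the start and the methyl is the only terminal site. Neutral hydrogenolysis (H2, Pd/C, EtOAc) releases 7, where the route is rejoined.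

**Step 1.** Proton transfer from the α-methylene of 2 to the dianion (enolization instead of acylation) and self-condensation of the ester can lower conversion. The triketone formed also consumes base. Fallback: set out from 2 and convert it with N,O-dimethylhydroxylamine hydrochloride and iPrMgCl into N-methoxy-N-methyloctanamide F4. F4 acylates 3 through a chelated tetrahedral adduct that persists until work-up, so no acidic triketone is present while 3 is being consumed. The route is rejoined at 4.

**Step 8.** Acyl transfer from the di-ortho-substituted chloride may be slow enough for hydrolysis to compete, and some acylation of the chelated 6-hydroxyl or base-induced acyl migration is possible. Fallback: set out from 13 and omit step 7. Trifluoroacetic anhydride in toluene at rt activates 13 as 2,4-bis(benzyloxy)-6-methylbenzoic trifluoroacetic anhydride F5. F5 acylates 10 under acidic, base-free conditions at the non-chelated 4-hydroxyl, and the route is rejoined at 15.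

## Further compounds

F1 | step 3 | 2,4-bis(benzyloxy)-6-heptylbenzoic acid | CCCCCCCc1cc(OCc2ccccc2)cc(OCc2ccccc2)c1C(=O)O
F2 | step 2 | benzyl 3,5-dioxohexanoate | CC(=O)CC(=O)CC(=O)OCc1ccccc1
F3 | step 2 | benzyl 3,5,7-trioxotetradecanoate | CCCCCCCC(=O)CC(=O)CC(=O)CC(=O)OCc1ccccc1
F4 | step 1 | N-methoxy-N-methyloctanamide | CCCCCCCC(=O)N(C)OC
F5 | step 8 | 2,4-bis(benzyloxy)-6-methylbenzoic trifluoroacetic anhydride | Cc1cc(OCc2ccccc2)cc(OCc2ccccc2)c1C(=O)OC(=O)C(F)(F)F
A1 | alternative 1 | 1,5-bis(benzyloxy)-2-iodo-3-methylbenzene | Cc1cc(OCc2ccccc2)cc(OCc2ccccc2)c1I
A2 | alternative 1 | carbon monoxide | [C-]#[O+]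
A3 | alternative 1 | palladium diacetate | CC(=O)[O-].CC(=O)[O-].[Pd+2]
A4 | alternative 1 | Xantphos (4,5-bis(diphenylphosphino)-9,9-dimethylxanthene) | CC1(C)c2cccc(P(c3ccccc3)c3ccccc3)c2Oc2c(P(c3ccccc3)c3ccccc3)cccc21
A5 | alternative 1 | benzyl 4-{[2,4-bis(benzyloxy)-6-methylbenzoyl]oxy}-2-heptyl-6-hydroxybenzoate | CCCCCCCc1cc(OC(=O)c2c(C)cc(OCc3ccccc3)cc2OCc2ccccc2)cc(O)c1C(=O)OCc1ccccc1
A6 | alternative 2 | benzyl 2-diazo-4-methylidene-3-oxoundecanoate | CCCCCCCC(=C)C(=O)C(=[N+]=[N-])C(=O)OCc1ccccc1
A7 | alternative 2 | benzyl 3-methylidene-2-(oxomethylidene)decanoate | CCCCCCCC(=C)C(=C=O)C(=O)OCc1ccccc1
A8 | alternative 2 | ethoxyethyne | CCOC#C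
A9 | alternative 2 | benzyl 6-ethoxy-2-heptyl-4-hydroxybenzoate | CCCCCCCc1cc(O)cc(OCC)c1C(=O)OCc1ccccc1
A10 | alternative 3 | benzyl dec-2-ynoate | CCCCCCCC#CC(=O)OCc1ccccc1
A11 | alternative 3 | 1,1-dimethoxy-3-(trimethylsilyloxy)buta-1,3-diene | COC(OC)=CC(=C)O[Si](C)(C)C
A12 | alternative 3 | benzyl 2-heptyl-4-hydroxy-6-methoxybenzoate | CCCCCCCc1cc(O)cc(OC)c1C(=O)OCc1ccccc1
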